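Assumption: the target has no stereocentre and no stereogenic double bond, and the 18-membered ring is taken to be conformationally mobile, so no stereochemical control is planned.

## Structural features

The target (C29H26O4) is a marchantin-type macrocyclic bis(bibenzyl), the ring A methyl ether of marchantin C, in which four benzene rings A–D are joined alternately by two diaryl ether oxygens (A–O–B and C–O–D) and two CH2CH2 bridges (B–C and D–A) into an 18-membered ring. Ring A is 1,2,3-trisubstituted (OMe on a1, ether oxygen on a6, bridge on a5), ring B is a meta-phenylene (ether oxygen on b1, bridge on b5, hydrogen on b2, b3, b4 and b6), ring C carries the bridge on c1, the free hydroxyl on c4 and the ether oxygen on c5, and ring D is a para-phenylene (oxygen on d1, bridge on d4). The only sensitive group is the free phenol of ring C, which has to be told apart from the methyl ether of ring A. The real difficulty lies in closing the macrocycle and in the A–O–B ether: the oxygen on a6 is flanked by OMe and by the bridge, and b1 belongs to a ring without any activating group, so neither SNAr nor a fast copper-mediated coupling is available at the dilution an 18-membered ring needs. The feature that the key step exploits is that b1(O), b6(H), b5(CH2) and b2(H) reproduce C4(O), C5(H), C6(CH3) and C3(H) of 4-hydroxy-6-methyl-2H-pyran-2-one, while b3 and b4 are two adjacent CH groups. Written as that pyranone, ring B has an electrophilic b1 (vinylogous acyl carbon) and a nucleophilic carbon on b5 (vinylogous enolate), so both of its links can be made by polar, metal-free reactions and the macrocycle can be closed by addition–elimination. In one sentence, ring B is created from the macrocyclic pyranone 16 by Diels–Alder addition of the acetylene equivalent 17 and loss of CO2.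

## Logic of the disconnections

**21 ⇒ 20.** The bond cut is O–CH2Ph on the c4 oxygen (a benzyl group is added in the backward sense). It distinguishes this oxygen from the methyl ether on a1 and from the a6 oxygen that must act as nucleophile. No skeletal simplification is gained, but every earlier intermediate is freed from a second acidic phenol. The demand is that hydrogenolysis comes last, after the reducible pyranone has gone.

**20 ⇒ 16 + 17 (key).** The bonds cut are b2–b3 and b4–b5 of ring B; b3 and b4 go back to 17, and b2 and b5 are rejoined through an O–C(=O) bridge. This replaces an inert meta-phenylene by a pyranone whose C4 and C6 side chain carry complementary polar reactivity. The gain is that 16 has one benzene ring fewer and every remaining bond to the ring B atoms can be made without a metal. The demand is that the pyranone of 16 reacts as a diene at C3/C6 with an electron-poor alkene near 180 °C, and that 18 and 19 lose CO2 and sulfinic acid while the rest of the macrocycle stays inert.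

**16 ⇒ 14 (via 15).** The bond cut is O–C4 between the a6 oxygen and the pyranone, which opens the 18-membered ring. C4–Br of a pyranone is a vinylogous acyl bromide, so the forward bond formation is an addition–elimination that is fast without metal even for a flanked phenoxide. The gain is an open chain that contains only unhindered, conventional bonds. The demand is that the phenoxide is set free only at this stage and only at high dilution.

**14 ⇒ 13.** The bond cut is C4–Br, traced back to C4–OH. The vinylogous acid is what C-alkylation of the pyranone delivers. The gain is access to the commodity pyranone 11. The demand is a bromination that spares the silyl and benzyl ethers.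

**13 ⇒ 10 + 11 (via 12).** The bond cut is CH2–CH2 of the B/C bridge, between the carbon on b5 (the C6 methyl of 11) and the carbon on c1. The methyl terminus of dianion 12 is a carbon nucleophile, so the bridge forms at its final oxidation level in one step. The gain is that four ring B carbons and one bridge carbon come from 11. The demand is C-alkylation at the methyl terminus, not at oxygen or C3, with a reactive benzylic bromide.

**10 ⇒ 9 ⇒ 8.** The bonds cut are C–Br and then C–H of the benzylic position (CH2Br ⇐ CH2OH ⇐ CHO). The aldehyde is the oxidation level in which the commercial ring C unit is available. The gain is direct access to 7. The demand is mild hydride reduction and neutral bromination.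

**8 ⇒ 6 + 7.** The bond cut is O–d1 of the C–O–D ether. This ether is unhindered on the ring D side and can be made by copper catalysis at normal concentration. The gain is two fragments of about equal size, one of them commercial. The demand is that the aldehyde and the silyl ether survive phosphate base at 90 °C.

**6 ⇒ 5 ⇒ 2 + 3 (via 4).** The bond cut is CH2–CH2 of the D/A bridge, traced back to C=C between the carbon on a5 and the carbon on d4. An aldehyde on a5 and a benzylic phosphonate are both at hand. The gain is two simple benzenes. The demand is a reduction of the C=C bond that leaves C–Br intact.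

**2 ⇒ 1.** The bond cut is O–Si on the a6 oxygen. The silyl group masks the phenol through steps 2 to 8 and is removed by the same fluoride that triggers ring closure. The gain is the commercial aldehyde 1, which already carries OMe, OH and CHO on a1, a6 and a5. The demand is a silyl ether bulky enough to resist base.

## Other disconnections considered

**Alternative 1:** The first plan that comes to mind cuts the D/A bridge as an alkene inside the ring. Forward, the phosphonium aldehyde A1 undergoes an intramolecular Wittig reaction to the macrocyclic stilbene A2, and hydrogenation (which also cleaves the benzyl ether) gives 21. All four arenes are bought as benzenes and the ethers are made by SNAr or Ullmann coupling. The chosen plan is preferred on step economy and on the nature of the ring closure: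
- In A1 every bridge carbon must pass through the aldehyde, alcohol, bromide and phosphonium levels, whereas the B/C bridge of 13 is made in one C-alkylation at its final oxidation level.
- The Wittig closure needs a strong base at high dilution and gives an E/Z mixture that only the final hydrogenation corrects.
- The A–O–B ether of A1 can only be made if ring A carries an activating formyl group next to the leaving group, which fixes the order of the whole assembly.

**Alternative 2:** The cut is O–b1 with ring B kept as a benzene. Forward, the bromophenol A3 undergoes intramolecular copper-catalysed O-arylation to give 20. The chosen plan is preferred on mechanism. The copper phenoxide of a di-ortho-substituted phenol would have to activate an unactivated aryl bromide, and this step slows further at the millimolar concentration that the 18-membered ring demands. Heating then favours reduction of the C–Br bond and intermolecular coupling. An SNAr variant would need a nitro group on ring B and three further steps to remove it. In the chosen plan the same two atoms are joined at 60 °C without metal, because b1 is at that moment C4 of a bromopyranone.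

**Alternative 3:** The cut is the same [4+2] retron of ring B, but used intramolecularly. Forward, the aryloxypyranone A4 with a tethered (E)-alkenyl sulfone closes ring B and the macrocycle in one thermal cascade to give 20. This closes two rings at once, and the electronic match places the chain-bearing alkene carbon on C3, hence meta to the oxygen. The chosen plan is preferred for three reasons:
- The β-alkyl alkenyl sulfone of A4 is a much weaker dienophile than 17.
- The cycloaddition would have to run at millimolar concentration through an 18-membered transition state, with the para-bridged 19-membered regioisomer as a competitor. With 17 in excess it runs concentrated and its regiochemistry is erased on aromatisation.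
- A4 needs a pyranone without the C6 methyl and a three-carbon homologation of ring C, so it cannot use 11 to build the B/C bridge and is longer.

Key step: step 10

## Route

Step 1
Reactants: 1 2-hydroxy-3-methoxybenzaldehyde (o-vanillin)
Product: 2 3-methoxy-2-{[tri(propan-2-yl)silyl]oxy}benzaldehyde
Conditions: i-Pr3SiCl, imidazole, DMAP (cat.), DMF, 40 °C
Reagents that add atoms: chlorotri(propan-2-yl)silane, CC(C)[Si](Cl)(C(C)C)C(C)C
Why: O-silylation of a phenol; the bulky silyl ether masks the a6 oxygen against base, hydride and mild acid and is cleaved only by fluoride in step 9.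

Step 2
Reactants: 2 3-methoxy-2-{[tri(propan-2-yl)silyl]oxy}benzaldehyde; 3 diethyl [(4-bromophenyl)methyl]phosphonate
Product: 5 {2-[(E)-2-(4-bromophenyl)ethenyl]-6-methoxyphenoxy}tri(propan-2-yl)silane, via sodium phosphonate carbanion 4 (not isolated)
Conditions: NaH, 15-crown-5 (cat.), THF, 0 °C → rt
Reagents that add atoms: none
Why: Horner–Wadsworth–Emmons olefination; benzylic phosphonate anions give (E)-stilbenes, and the geometry is of no consequence after step 3.

Step 3
Reactants: 5 {2-[(E)-2-(4-bromophenyl)ethenyl]-6-methoxyphenoxy}tri(propan-2-yl)silane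
Product: 6 {2-[2-(4-bromophenyl)ethyl]-6-methoxyphenoxy}tri(propan-2-yl)silane
Conditions: TsNHNH2, NaOAc, DME/H2O, reflux
Reagents that add atoms: none
Why: Diimide reduction (concerted syn transfer of two hydrogens) saturates the stilbene double bond without hydrogenolysis of the C–Br bond needed in step 4.

Step 4
Reactants: 6 {2-[2-(4-bromophenyl)ethyl]-6-methoxyphenoxy}tri(propan-2-yl)silane; 7 4-(benzyloxy)-3-hydroxybenzaldehyde
Product: 8 4-(benzyloxy)-3-{4-[2-(3-methoxy-2-{[tri(propan-2-yl)silyl]oxy}phenyl)ethyl]phenoxy}benzaldehyde
Conditions: CuI (10 mol%), pyridine-2-carboxylic acid (20 mol%), K3PO4, DMSO, 90 °C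
Reagents that add atoms: none
Why: Ullmann-type copper-catalysed O-arylation; an unhindered para-alkyl aryl bromide and an ortho-alkoxy phenol are standard partners, and the aldehyde and the hindered silyl ether should tolerate the phosphate base.

Step 5
Reactants: 8 4-(benzyloxy)-3-{4-[2-(3-methoxy-2-{[tri(propan-2-yl)silyl]oxy}phenyl)ethyl]phenoxy}benzaldehyde
Product: 9 [4-(benzyloxy)-3-{4-[2-(3-methoxy-2-{[tri(propan-2-yl)silyl]oxy}phenyl)ethyl]phenoxy}phenyl]methanol
Conditions: NaBH4, MeOH/THF, 0 °C
Reagents that add atoms: none
Why: Hydride reduction of the aryl aldehyde to the benzylic alcohol; silyl ether, benzyl ether and diaryl ether are inert to NaBH4.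

Step 6
Reactants: 9 [4-(benzyloxy)-3-{4-[2-(3-methoxy-2-{[tri(propan-2-yl)silyl]oxy}phenyl)ethyl]phenoxy}phenyl]methanol
Product: 10 {2-[2-(4-{2-(benzyloxy)-5-(bromomethyl)phenoxy}phenyl)ethyl]-6-methoxyphenoxy}tri(propan-2-yl)silane
Conditions: CBr4, PPh3, CH2Cl2, 0 °C
Reagents that add atoms: carbon tetrabromide, BrC(Br)(Br)Br
Why: Appel reaction; bromide displaces the alkoxyphosphonium group (SN2) under neutral conditions, which suits this electron-rich, labile benzylic bromide, used without storage.

Step 7
Reactants: 10 {2-[2-(4-{2-(benzyloxy)-5-(bromomethyl)phenoxy}phenyl)ethyl]-6-methoxyphenoxy}tri(propan-2-yl)silane; 11 4-hydroxy-6-methyl-2H-pyran-2-one (triacetic acid lactone)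
Product: 13 6-{2-[4-(benzyloxy)-3-{4-[2-(3-methoxy-2-{[tri(propan-2-yl)silyl]oxy}phenyl)ethyl]phenoxy}phenyl]ethyl}-4-hydroxy-2H-pyran-2-one, via dilithium dianion of triacetic acid lactone 12 (not isolated)
Conditions: 11 (3 equiv), LiN(i-Pr)2 (6 equiv), THF/DMPU, −78 °C; then 10, −78 → −20 °C; aq. HCl
Reagents that add atoms: none
Why: Alkylation of the dianion of a 4-hydroxy-6-methylpyranone, a known reaction type; the second deprotonation gives a C6-methylene carbanion far more nucleophilic than the oxygen or C3 of the monoanion, so the benzylic bromide is attacked by that carbon (SN2) and the B/C bridge forms at its final oxidation level. Excess dianion limits double alkylation.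

Step 8
Reactants: 13 6-{2-[4-(benzyloxy)-3-{4-[2-(3-methoxy-2-{[tri(propan-2-yl)silyl]oxy}phenyl)ethyl]phenoxy}phenyl]ethyl}-4-hydroxy-2H-pyran-2-one
Product: 14 6-{2-[4-(benzyloxy)-3-{4-[2-(3-methoxy-2-{[tri(propan-2-yl)silyl]oxy}phenyl)ethyl]phenoxy}phenyl]ethyl}-4-bromo-2H-pyran-2-one
Conditions: PBr3, DMF, 0 → 60 °C
Reagents that add atoms: phosphorus tribromide, BrP(Br)Br
Why: Conversion of a vinylogous acid into the vinylogous acyl bromide: the bromoiminium reagent from PBr3 and DMF activates the C4 oxygen and bromide adds to C4 and expels it; aryl silyl and benzyl ethers should withstand these mildly acidic conditions.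

Step 9
Reactants: 14 6-{2-[4-(benzyloxy)-3-{4-[2-(3-methoxy-2-{[tri(propan-2-yl)silyl]oxy}phenyl)ethyl]phenoxy}phenyl]ethyl}-4-bromo-2H-pyran-2-one
Product: 16 macrocyclic pyranone: the 18-membered ring of 20 with ring B replaced by a 2H-pyran-2-one bound through C4 to the a6 oxygen and through C6 to the bridge to ring C, via cesium phenoxide 15 (not isolated)
Conditions: CsF, 4 Å molecular sieves, DMF (1 mM), 60 °C
Reagents that add atoms: none
Why: Fluoride cleaves the aryl silyl ether and the flanked phenoxide adds to C4 of the bromopyranone with loss of bromide (vinylogous acyl substitution, the known reaction of 4-halo-2H-pyran-2-ones with phenoxides), closing the 18-membered ring. The low barrier of this addition–elimination, which a benzenoid ring B could not offer, is what permits millimolar concentration.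

Step 10
Reactants: 16 macrocyclic pyranone; 17 (ethenesulfonyl)benzene (phenyl vinyl sulfone)
Product: 20 benzyl ether of the target at the c4 oxygen of ring C, via bridged lactone cycloadduct 18 (not isolated), via cyclohexadienyl sulfone 19 (not isolated)
Conditions: 17 (10 equiv), i-Pr2NEt (3 equiv), BHT (cat.), 1,2-dichlorobenzene, 180 °C, sealed tube
Reagents that add atoms: none
Why: Normal-electron-demand Diels–Alder reaction of the 4-aryloxy-6-alkylpyranone diene of 16 (C3=C4–C5=C6, with the aryloxy donor on C4 and the ring oxygen and alkyl group on C6 expected to put the largest HOMO coefficient on C3) with the electron-poor alkene 17; the closest known reaction type is the cycloaddition of 2H-pyran-2-ones with vinyl sulfones as alkyne equivalents followed by CO2 extrusion and sulfinate loss, together with the thermal cycloadditions of 4-alkoxy-6-methylpyranones with acetylenic esters. The CH2 terminus of 17 should bond to C3 and the sulfonyl-bearing carbon to C6, giving the bridged lactone 18 as an endo/exo mixture. At 180 °C 18 loses CO2 by retro-[4+2] reaction to the cyclohexa-1,3-diene 19, and amine-assisted anti elimination of benzenesulfinic acid across its two sp3 carbons is driven by aromatisation to ring B of 20. Ring B is thus closed by an intermolecular [4+2] annulation (bonds b2–b3 and b4–b5) on a preformed macrocycle, so no macrocyclic transition state is involved. No stereocentre survives, since those of 18 and 19 are erased, and for the same reason neither the endo/exo outcome nor the orientation of 17 matters: both modes leave hydrogen on b3 and b4. The selectivity needed is chemoselectivity for the single diene of 16 (the benzene rings, the benzyl ether and the diaryl ethers are inert to 17) and suppression of a second cycloaddition of 19 with 17, which the amine base should secure by making sulfinate loss fast and by trapping the acid. The accepted risk is the modest dienophilicity of 17 toward this pyranone, offset by its large excess at high concentration.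

Step 11
Reactants: 20 benzyl ether of the target at the c4 oxygen of ring C
Product: 21 target CNP0309263.0: ring A methyl ether of marchantin C with OMe on a1 and free OH on c4
Conditions: H2 (1 atm), Pd/C, EtOAc/MeOH, rt
Reagents that add atoms: none
Why: Hydrogenolysis of the benzyl aryl ether; diaryl ethers, the methyl ether and the saturated bridges are inert, and no reducible pyranone remains.

## Compound list

1 | 2-hydroxy-3-methoxybenzaldehyde (o-vanillin) | COc1cccc(C=O)c1O | starting material
2 | 3-methoxy-2-{[tri(propan-2-yl)silyl]oxy}benzaldehyde | COc1cccc(C=O)c1O[Si](C(C)C)(C(C)C)C(C)C | intermediate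
3 | diethyl [(4-bromophenyl)methyl]phosphonate | CCOP(=O)(Cc1ccc(Br)cc1)OCC | starting material
4 | sodium (4-bromophenyl)(diethoxyphosphoryl)methanide | [Na+].CCOP(=O)([CH-]c1ccc(Br)cc1)OCC | intermediate (not isolated)
5 | {2-[(E)-2-(4-bromophenyl)ethenyl]-6-methoxyphenoxy}tri(propan-2-yl)silane | COc1cccc(/C=C/c2ccc(Br)cc2)c1O[Si](C(C)C)(C(C)C)C(C)C | intermediate
6 | {2-[2-(4-bromophenyl)ethyl]-6-methoxyphenoxy}tri(propan-2-yl)silane | COc1cccc(CCc2ccc(Br)cc2)c1O[Si](C(C)C)(C(C)C)C(C)C | intermediate
7 | 4-(benzyloxy)-3-hydroxybenzaldehyde | O=Cc1ccc(OCc2ccccc2)c(O)c1 | starting material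
8 | 4-(benzyloxy)-3-{4-[2-(3-methoxy-2-{[tri(propan-2-yl)silyl]oxy}phenyl)ethyl]phenoxy}benzaldehyde | COc1cccc(CCc2ccc(Oc3cc(C=O)ccc3OCc3ccccc3)cc2)c1O[Si](C(C)C)(C(C)C)C(C)C | intermediate
9 | [4-(benzyloxy)-3-{4-[2-(3-methoxy-2-{[tri(propan-2-yl)silyl]oxy}phenyl)ethyl]phenoxy}phenyl]methanol | COc1cccc(CCc2ccc(Oc3cc(CO)ccc3OCc3ccccc3)cc2)c1O[Si](C(C)C)(C(C)C)C(C)C | intermediate
10 | {2-[2-(4-{2-(benzyloxy)-5-(bromomethyl)phenoxy}phenyl)ethyl]-6-methoxyphenoxy}tri(propan-2-yl)silane | COc1cccc(CCc2ccc(Oc3cc(CBr)ccc3OCc3ccccc3)cc2)c1O[Si](C(C)C)(C(C)C)C(C)C | intermediate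
11 | 4-hydroxy-6-methyl-2H-pyran-2-one (triacetic acid lactone) | CC1=CC(O)=CC(=O)O1 | starting material
12 | dilithium 6-methanidyl-2-oxo-2H-pyran-4-olate (dianion of 11) | [Li+].[Li+].[CH2-]C1=CC([O-])=CC(=O)O1 | intermediate (not isolated)
13 | 6-{2-[4-(benzyloxy)-3-{4-[2-(3-methoxy-2-{[tri(propan-2-yl)silyl]oxy}phenyl)ethyl]phenoxy}phenyl]ethyl}-4-hydroxy-2H-pyran-2-one | COc1cccc(CCc2ccc(Oc3cc(CCC4=CC(O)=CC(=O)O4)ccc3OCc3ccccc3)cc2)c1O[Si](C(C)C)(C(C)C)C(C)C | intermediate
14 | 6-{2-[4-(benzyloxy)-3-{4-[2-(3-methoxy-2-{[tri(propan-2-yl)silyl]oxy}phenyl)ethyl]phenoxy}phenyl]ethyl}-4-bromo-2H-pyran-2-one | COc1cccc(CCc2ccc(Oc3cc(CCC4=CC(Br)=CC(=O)O4)ccc3OCc3ccccc3)cc2)c1O[Si](C(C)C)(C(C)C)C(C)C | intermediate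
15 | cesium 2-{2-[4-(2-(benzyloxy)-5-[2-(4-bromo-2-oxo-2H-pyran-6-yl)ethyl]phenoxy)phenyl]ethyl}-6-methoxyphenolate | [Cs+].COc1cccc(CCc2ccc(Oc3cc(CCC4=CC(Br)=CC(=O)O4)ccc3OCc3ccccc3)cc2)c1[O-] | intermediate (not isolated)
16 | macrocyclic pyranone (18-membered; pyranone C4 on the a6 oxygen, C6 on the bridge to ring C; c4 oxygen benzylated) | COc1cccc2c1OC1=CC(=O)OC(=C1)CCc1ccc(OCc3ccccc3)c(c1)Oc1ccc(cc1)CC2 | intermediate
17 | (ethenesulfonyl)benzene (phenyl vinyl sulfone) | C=CS(=O)(=O)c1ccccc1 | starting material
18 | bridged lactone cycloadduct of 16 and 17 (2-oxabicyclo[2.2.2]oct-5-en-3-one across former C3 and C6; phenylsulfonyl on the carbon next to former C6; racemic endo/exo mixture, so no descriptors) | COc1cccc2c1OC4=CC5(OC(=O)C4CC5S(=O)(=O)c6ccccc6)CCc1ccc(OCc3ccccc3)c(c1)Oc1ccc(cc1)CC2 | intermediate (not isolated)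
19 | cyclohexa-1,3-dienyl sulfone formed from 18 by loss of CO2 (racemic, so no descriptor) | COc1cccc2c1OC4=CCC(S(=O)(=O)c6ccccc6)C(=C4)CCc1ccc(OCc3ccccc3)c(c1)Oc1ccc(cc1)CC2 | intermediate (not isolated)
20 | benzyl ether of the target at the c4 oxygen of ring C | COc1cccc2c1Oc1cccc(c1)CCc1ccc(OCc3ccccc3)c(c1)Oc1ccc(cc1)CC2 | intermediate
21 | CNP0309263.0, ring A methyl ether of marchantin C (achiral) | COc1cccc2c1Oc1cccc(c1)CCc1ccc(O)c(c1)Oc1ccc(cc1)CC2 | target

## Step count and least certain steps

Total step count: 11. Longest linear sequence: 11 steps (1 to 21); 3, 7, 11 and 17 enter at steps 2, 4, 7 and 10.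

**Step 10 (key step).** Three processes may interfere. The cycloaddition may be too slow, since a lactone-containing diene meets a mono-activated alkene, and thermal degradation could then win. A second cycloaddition of 17 onto the electron-rich diene 19 could occur before the sulfinate is lost. Strong acid from disproportionation of sulfinic acid could debenzylate the product if the base is exhausted. The fallback abandons the pyranone logic, sets out from 8 and returns at 21. Desilylation of 8 (Bu4NF, AcOH, THF) gives the phenol aldehyde 4-(benzyloxy)-3-{4-[2-(2-hydroxy-3-methoxyphenyl)ethyl]phenoxy}benzaldehyde F1. Copper-catalysed O-arylation with 3-bromobenzaldehyde (CuI, pyridine-2-carboxylic acid, K3PO4, DMSO, 110 °C) gives the dialdehyde 4-(benzyloxy)-3-(4-{2-[2-(3-formylphenoxy)-3-methoxyphenyl]ethyl}phenoxy)benzaldehyde F2. McMurry coupling at high dilution (TiCl4, Zn, pyridine, THF, reflux) closes the ring at the B/C bridge as the macrocyclic stilbene benzyl ether F3 (E/Z mixture). Hydrogenation (H2, Pd/C) saturates the alkene and cleaves the benzyl ether to give 21.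

**Step 9.** Intermolecular addition–elimination could lead to oligomers. Adventitious water could hydrolyse the C4–Br bond to the unreactive pyranolate. Phenoxide or fluoride could open the lactone by attack at C2 or C6. The fallback moves the ring closure to the C–C bond of the B/C bridge, sets out from 9 and 11 and returns at 16. Compound 11 is converted (PBr3, DMF) into 4-bromo-6-methyl-2H-pyran-2-one F4. Compound 9 and F4 with CsF in DMF give, by desilylation and intermolecular addition–elimination, 4-[2-(2-{4-[2-(benzyloxy)-5-(hydroxymethyl)phenoxy]phenyl}ethyl)-6-methoxyphenoxy]-6-methyl-2H-pyran-2-one F5. CBr4 and PPh3 give the benzylic bromide 4-[2-(2-{4-[2-(benzyloxy)-5-(bromomethyl)phenoxy]phenyl}ethyl)-6-methoxyphenoxy]-6-methyl-2H-pyran-2-one F6. Slow addition of F6 to LiN(SiMe3)2 in THF at −78 °C under high dilution deprotonates the C6 methyl group, and intramolecular C-benzylation of the dienolate gives 16.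

**Step 7.** Alkylation could occur on oxygen or C3, or twice. Proton transfer could quench the dianion. The electron-rich benzylic bromide could decompose before it is attacked. The fallback uses a monoanion with the C4 oxygen masked, sets out from 10 and 11 and returns at 13. Mitsunobu O-alkylation of 11 ((4-methoxyphenyl)methanol, PPh3, diisopropyl azodicarboxylate) gives 4-[(4-methoxyphenyl)methoxy]-6-methyl-2H-pyran-2-one F7. Deprotonation of its C6 methyl group (LiN(i-Pr)2, THF, −78 °C) and alkylation with 10 give 6-{2-[4-(benzyloxy)-3-{4-[2-(3-methoxy-2-{[tri(propan-2-yl)silyl]oxy}phenyl)ethyl]phenoxy}phenyl]ethyl}-4-[(4-methoxyphenyl)methoxy]-2H-pyran-2-one F8. CF3CO2H and anisole in CH2Cl2 at 0 °C remove the 4-methoxybenzyl group to give 13.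

**Step 8.** The iminium reagent could formylate C3, and HBr could cleave the silyl ether. The fallback activates the C4 oxygen under basic conditions, sets out from 13 and returns at 16. 2,4,6-Tri(propan-2-yl)benzenesulfonyl chloride and Et3N in CH2Cl2 give 6-{2-[4-(benzyloxy)-3-{4-[2-(3-methoxy-2-{[tri(propan-2-yl)silyl]oxy}phenyl)ethyl]phenoxy}phenyl]ethyl}-2-oxo-2H-pyran-4-yl 2,4,6-tri(propan-2-yl)benzenesulfonate F9, whose hindered sulfur should disfavour sulfonyl transfer to the phenoxide. CsF in DMF at the dilution of step 9 then gives 16 by desilylation and displacement of the sulfonate.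

**Step 4.** Silyl transfer from the a6 oxygen to the phenoxide of 7, or plain desilylation in hot basic DMSO, would free the ring A phenol, which would then be arylated in competition. The fallback replaces the hot Ullmann coupling by an oxidative coupling at room temperature, sets out from 6 and returns at 8. Bromine–lithium exchange and borylation (n-BuLi, THF, −78 °C; B(Oi-Pr)3; aq. NH4Cl) give {4-[2-(3-methoxy-2-{[tri(propan-2-yl)silyl]oxy}phenyl)ethyl]phenyl}boronic acid F10. Chan–Lam coupling with 7 (Cu(OAc)2, pyridine, 4 Å molecular sieves, CH2Cl2, air, rt) gives 8.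

## Further compounds

F1 | step 10 | 4-(benzyloxy)-3-{4-[2-(2-hydroxy-3-methoxyphenyl)ethyl]phenoxy}benzaldehyde | COc1cccc(CCc2ccc(Oc3cc(C=O)ccc3OCc3ccccc3)cc2)c1O
F2 | step 10 | 4-(benzyloxy)-3-(4-{2-[2-(3-formylphenoxy)-3-methoxyphenyl]ethyl}phenoxy)benzaldehyde | COc1cccc(CCc2ccc(Oc3cc(C=O)ccc3OCc3ccccc3)cc2)c1Oc1cccc(C=O)c1
F3 | step 10 | macrocyclic stilbene benzyl ether with the alkene between rings B and C (E/Z mixture, geometry not specified) | COc1cccc2c1Oc1cccc(c1)C=Cc1ccc(OCc3ccccc3)c(c1)Oc1ccc(cc1)CC2
F4 | step 9 | 4-bromo-6-methyl-2H-pyran-2-one | CC1=CC(Br)=CC(=O)O1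
F5 | step 9 | 4-[2-(2-{4-[2-(benzyloxy)-5-(hydroxymethyl)phenoxy]phenyl}ethyl)-6-methoxyphenoxy]-6-methyl-2H-pyran-2-one | COc1cccc(CCc2ccc(Oc3cc(CO)ccc3OCc3ccccc3)cc2)c1OC1=CC(=O)OC(C)=C1
F6 | step 9 | 4-[2-(2-{4-[2-(benzyloxy)-5-(bromomethyl)phenoxy]phenyl}ethyl)-6-methoxyphenoxy]-6-methyl-2H-pyran-2-one | COc1cccc(CCc2ccc(Oc3cc(CBr)ccc3OCc3ccccc3)cc2)c1OC1=CC(=O)OC(C)=C1
F7 | step 7 | 4-[(4-methoxyphenyl)methoxy]-6-methyl-2H-pyran-2-one | COc1ccc(COC2=CC(=O)OC(C)=C2)cc1
F8 | step 7 | 6-{2-[4-(benzyloxy)-3-{4-[2-(3-methoxy-2-{[tri(propan-2-yl)silyl]oxy}phenyl)ethyl]phenoxy}phenyl]ethyl}-4-[(4-methoxyphenyl)methoxy]-2H-pyran-2-one | COc1cccc(CCc2ccc(Oc3cc(CCC4=CC(OCc5ccc(OC)cc5)=CC(=O)O4)ccc3OCc3ccccc3)cc2)c1O[Si](C(C)C)(C(C)C)C(C)C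
F9 | step 8 | 6-{2-[4-(benzyloxy)-3-{4-[2-(3-methoxy-2-{[tri(propan-2-yl)silyl]oxy}phenyl)ethyl]phenoxy}phenyl]ethyl}-2-oxo-2H-pyran-4-yl 2,4,6-tri(propan-2-yl)benzenesulfonate | COc1cccc(CCc2ccc(Oc3cc(CCC4=CC(OS(=O)(=O)c5c(C(C)C)cc(C(C)C)cc5C(C)C)=CC(=O)O4)ccc3OCc3ccccc3)cc2)c1O[Si](C(C)C)(C(C)C)C(C)C
F10 | step 4 | {4-[2-(3-methoxy-2-{[tri(propan-2-yl)silyl]oxy}phenyl)ethyl]phenyl}boronic acid | COc1cccc(CCc2ccc(B(O)O)cc2)c1O[Si](C(C)C)(C(C)C)C(C)C
A1 | alternative 1 | {4-[2-(benzyloxy)-5-{2-[3-(2-formyl-6-methoxyphenoxy)phenyl]ethyl}phenoxy]benzyl}triphenylphosphonium bromide | COc1cccc(C=O)c1Oc1cccc(CCc2ccc(OCc3ccccc3)c(Oc3ccc(C[P+](c4ccccc4)(c4ccccc4)c4ccccc4)cc3)c2)c1.[Br-]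
A2 | alternative 1 | macrocyclic stilbene benzyl ether with the alkene between rings A and D (E/Z mixture, geometry not specified) | COc1cccc2c1Oc1cccc(c1)CCc1ccc(OCc3ccccc3)c(c1)Oc1ccc(cc1)C=C2
A3 | alternative 2 | 2-{2-[4-(2-(benzyloxy)-5-[2-(3-bromophenyl)ethyl]phenoxy)phenyl]ethyl}-6-methoxyphenol | COc1cccc(CCc2ccc(Oc3cc(CCc4cccc(Br)c4)ccc3OCc3ccccc3)cc2)c1O
A4 | alternative 3 | 4-{2-[2-(4-{2-(benzyloxy)-5-[(3E)-4-(phenylsulfonyl)but-3-en-1-yl]phenoxy}phenyl)ethyl]-6-methoxyphenoxy}-2H-pyran-2-one | COc1cccc(CCc2ccc(Oc3cc(CC/C=C/S(=O)(=O)c4ccccc4)ccc3OCc3ccccc3)cc2)c1OC1=CC(=O)OC=C1
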